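**Strategy.** The target is cut at both ends of its CH2–CH2 bridge, which carries C1 of ring A (the 3,5-dimethoxy ring, benzylated at C2) on one carbon and C1 of ring B (the 3-hydroxyphenyl ring) on the other. A palladium-catalysed conjunctive coupling on a vinylboron linchpin forms both aryl–carbon bonds in one operation: the ring B aryl migrates from boron to the boron-bearing carbon, while the terminal carbon is joined to ring A. The precursor is the ring A triflate with the protected 4-hydroxybenzyl group (ring C) already at C2, built regiospecifically from a 2-hydroxybenzaldehyde, together with a lithium aryl(vinyl)borate. Protodeboronation and one hydrogenolysis finish the synthesis.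

Key step: step 4

Remarks on the chemistry:
- The target (gymconopin D) is achiral.
- Direct benzylation of 3,5-dimethoxyphenol would have to choose among C2, C4 and oxygen. The C2 benzyl carbon is therefore taken from an aldehyde that already sits at that position.
- The boron-bearing carbon of 10 is formed under a chiral ligand, so 10 is expected as an unequal mixture of enantiomers rather than a racemate. Its configuration is immaterial, because step 5 turns this carbon into CH2.

**Step 1**
Reactants: 1 2-hydroxy-4,6-dimethoxybenzaldehyde; 2 4-(benzyloxy)phenylmagnesium bromide (commercial THF solution)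
Product: 3 racemic 2-{[4-(benzyloxy)phenyl](hydroxy)methyl}-3,5-dimethoxyphenol
Conditions: 2 (2.3 equiv), THF, 0 °C to rt; sat. aq. NH4Cl; crude product carried on
Reagents that add atoms: none
Why: Aryl Grignard 1,2-addition to the aldehyde after the first equivalent has formed the magnesium phenoxide, which fixes the benzylic carbon at C2 of ring A through the starting material; the carbinol centre is racemic and is removed in step 2.

**Step 2**
Reactants: 3 racemic 2-{[4-(benzyloxy)phenyl](hydroxy)methyl}-3,5-dimethoxyphenol
Product: 4 2-[4-(benzyloxy)benzyl]-3,5-dimethoxyphenol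
Conditions: Et3SiH (3 equiv), CF3CO2H (5 equiv), CH2Cl2, 0 °C
Reagents that add atoms: none
Why: Ionic hydrogenation, in which the carbinol ionises readily to a doubly aryl-stabilised benzylic cation that takes hydride from the silane, while the aryl benzyl and methyl ethers should survive brief exposure to dilute acid at 0 °C.

**Step 3**
Reactants: 4 2-[4-(benzyloxy)benzyl]-3,5-dimethoxyphenol
Product: 5 2-[4-(benzyloxy)benzyl]-3,5-dimethoxyphenyl trifluoromethanesulfonate
Conditions: Tf2O, pyridine, CH2Cl2, 0 °C
Reagents that add atoms: trifluoromethanesulfonic anhydride (Tf2O), O=S(=O)(OS(=O)(=O)C(F)(F)F)C(F)(F)F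
Why: Standard O-sulfonylation of a phenol to the aryl triflate, which tolerates the ethers and the ortho benzyl group.

**Step 4**
Reactants: 5 2-[4-(benzyloxy)benzyl]-3,5-dimethoxyphenyl trifluoromethanesulfonate; 6 1-(benzyloxy)-3-bromobenzene; 7 vinylboronic acid pinacol ester
Product: 10 2-(2-{2-[4-(benzyloxy)benzyl]-3,5-dimethoxyphenyl}-1-[3-(benzyloxy)phenyl]ethyl)-4,4,5,5-tetramethyl-1,3,2-dioxaborolane, via 3-(benzyloxy)phenyllithium 8 (not isolated), via lithium aryl(vinyl)borate 9 (not isolated)
Conditions: 6, t-BuLi (2.0 equiv), Et2O, −78 °C; 7, −78 °C to rt; evaporate; then 5 (limiting), Pd(OAc)2 (3 mol%), MandyPhos ligand 1,1′-bis[bis(4-methoxy-3,5-dimethylphenyl)phosphino]-2,2′-bis[α-(dimethylamino)benzyl]ferrocene (3.6 mol%), NaOTf (2 equiv), THF, 60 °C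
Reagents that add atoms: none
Why: Bromine–lithium exchange on 6 gives aryllithium 8, which adds to boron of 7 to give the four-coordinate borate 9; oxidative addition of triflate 5 to zerovalent palladium (from Pd(OAc)2 and the bisphosphine) gives a cationic aryl complex of divalent palladium that binds the vinyl group of 9, triggers 1,2-migration of the 3-(benzyloxy)phenyl group from boron to the boron-bearing carbon as palladium bonds the terminal carbon, and reductive elimination then forms the C1(ring A)–CH2 bond. The closest known reaction type is the palladium-catalysed conjunctive cross-coupling of vinylboron ate complexes with aryl triflates, applied here with an aryl migrating group and an ortho-substituted electrophile. No ring is closed. The one new stereocentre, the boron-bearing benzylic carbon, is set under ligand control (migration anti to palladium on the bound alkene) and needs no control, since step 5 converts it into CH2. The step needs chemoselectivity for the metallate shift over direct Suzuki-type transfer of the aryl or vinyl group and over β-hydride elimination: the triflate leaving group and the chelating bisphosphine should keep palladium cationic with an open site for the alkene, NaOTf removes the bromide from the exchange as insoluble NaBr before it can occupy that site, and ipso substitution of the triflate fixes the position on ring A. The unhindered meta-substituted migrating aryl should offset the steric demand of the ortho benzyl group on the electrophile.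

**Step 5**
Reactants: 10 2-(2-{2-[4-(benzyloxy)benzyl]-3,5-dimethoxyphenyl}-1-[3-(benzyloxy)phenyl]ethyl)-4,4,5,5-tetramethyl-1,3,2-dioxaborolane
Product: 11 1-{2-[3-(benzyloxy)phenyl]ethyl}-2-[4-(benzyloxy)benzyl]-3,5-dimethoxybenzene
Conditions: TBAF·3H2O (3 equiv), toluene, 80 °C
Reagents that add atoms: none
Why: Fluoride-promoted protodeboronation of a secondary benzylic boronic ester, in which fluoride coordinates boron and the benzylic C–B bond of the resulting ate complex is protonated by the water of hydration, erasing the stereocentre and leaving all ethers untouched.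

**Step 6**
Reactants: 11 1-{2-[3-(benzyloxy)phenyl]ethyl}-2-[4-(benzyloxy)benzyl]-3,5-dimethoxybenzene
Product: 12 gymconopin D, 3-{2-[2-(4-hydroxybenzyl)-3,5-dimethoxyphenyl]ethyl}phenol
Conditions: H2 (1 atm), Pd/C (10% palladium on carbon), EtOAc/MeOH, rt
Reagents that add atoms: none
Why: Catalytic hydrogenolysis of both aryl benzyl ethers over palladium on carbon, under which the aryl methyl ethers, the diarylmethane CH2 and the bibenzyl bridge are inert.

**Compound list**
1 | 2-hydroxy-4,6-dimethoxybenzaldehyde | COc1cc(O)c(C=O)c(OC)c1 | starting material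
2 | 4-(benzyloxy)phenylmagnesium bromide | Br[Mg]c1ccc(OCc2ccccc2)cc1 | starting material
3 | racemic 2-{[4-(benzyloxy)phenyl](hydroxy)methyl}-3,5-dimethoxyphenol | COc1cc(O)c(C(O)c2ccc(OCc3ccccc3)cc2)c(OC)c1 | intermediate
4 | 2-[4-(benzyloxy)benzyl]-3,5-dimethoxyphenol | COc1cc(O)c(Cc2ccc(OCc3ccccc3)cc2)c(OC)c1 | intermediate
5 | 2-[4-(benzyloxy)benzyl]-3,5-dimethoxyphenyl trifluoromethanesulfonate | COc1cc(OC)c(Cc2ccc(OCc3ccccc3)cc2)c(OS(=O)(=O)C(F)(F)F)c1 | intermediate
6 | 1-(benzyloxy)-3-bromobenzene | Brc1cccc(OCc2ccccc2)c1 | starting material
7 | vinylboronic acid pinacol ester (2-ethenyl-4,4,5,5-tetramethyl-1,3,2-dioxaborolane) | C=CB1OC(C)(C)C(C)(C)O1 | starting material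
8 | 3-(benzyloxy)phenyllithium | [Li]c1cccc(OCc2ccccc2)c1 | intermediate
9 | lithium [3-(benzyloxy)phenyl](ethenyl)(pinacolato)borate | [Li+].C=C[B-]1(c2cccc(OCc3ccccc3)c2)OC(C)(C)C(C)(C)O1 | intermediate
10 | 2-(2-{2-[4-(benzyloxy)benzyl]-3,5-dimethoxyphenyl}-1-[3-(benzyloxy)phenyl]ethyl)-4,4,5,5-tetramethyl-1,3,2-dioxaborolane; one stereocentre at the boron-bearing carbon, mixture of enantiomers, configuration unassigned and immaterial | COc1cc(CC(B2OC(C)(C)C(C)(C)O2)c2cccc(OCc3ccccc3)c2)c(Cc2ccc(OCc3ccccc3)cc2)c(OC)c1 | intermediate
11 | 1-{2-[3-(benzyloxy)phenyl]ethyl}-2-[4-(benzyloxy)benzyl]-3,5-dimethoxybenzene | COc1cc(CCc2cccc(OCc3ccccc3)c2)c(Cc2ccc(OCc3ccccc3)cc2)c(OC)c1 | intermediate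
12 | gymconopin D, 3-{2-[2-(4-hydroxybenzyl)-3,5-dimethoxyphenyl]ethyl}phenol (achiral) | COc1cc(CCc2cccc(O)c2)c(Cc2ccc(O)cc2)c(OC)c1 | target

**Step count.** Total: 6 steps. Longest linear sequence: 6 steps (1 → 3 → 4 → 5 → 10 → 11 → 12).

**Steps most likely to fail**

Step 4. Oxidative addition of the ortho-benzylated, electron-rich triflate may be slow. Direct transfer of the aryl or vinyl group from boron, β-hydride elimination, or attack of the borate at the sulfonyl group could then overtake the metallate shift. The fallback builds the bridge by two conventional couplings and sets out from triflate 5. Suzuki–Miyaura coupling of 5 with vinylboronic ester 7 (PdCl2(dppf), K3PO4, dioxane/H2O, 90 °C) should give the styrene 2-[4-(benzyloxy)benzyl]-1-ethenyl-3,5-dimethoxybenzene F1. Mizoroki–Heck arylation of F1 with bromide 6 (Pd(OAc)2, P(o-tol)3, Et3N, DMF, 100 °C) should give the stilbene 1-{(E)-2-[3-(benzyloxy)phenyl]ethenyl}-2-[4-(benzyloxy)benzyl]-3,5-dimethoxybenzene F2. Hydrogenation under the conditions of step 6 should then saturate the alkene and remove both benzyl groups, so the fallback comes back to the route at target 12.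

Step 5. Protonolysis of the secondary benzylic C–B bond may be sluggish, with slow decomposition on prolonged heating with fluoride. The fallback replaces protonolysis by oxidation and hydrogenolysis and sets out from boronate 10. Oxidation (NaOH, H2O2, THF/H2O, 0 °C) should give the alcohol 2-{2-[4-(benzyloxy)benzyl]-3,5-dimethoxyphenyl}-1-[3-(benzyloxy)phenyl]ethan-1-ol F3. Hydrogenation over palladium on carbon in acetic acid with a catalytic amount of HClO4 (H2, 3 atm, 40 °C) should then cleave the benzylic C–OH bond together with both benzyl ethers, so the fallback comes back at target 12.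

Step 1. Addition to the chelated, electron-rich phenoxide aldehyde may be incomplete, and the ortho-hydroxy carbinol may condense with itself through a quinone methide during work-up. The fallback masks the phenol as the triflate before the carbon–carbon bond is made and sets out from aldehyde 1. Tf2O and pyridine in CH2Cl2 at 0 °C should give 2-formyl-3,5-dimethoxyphenyl trifluoromethanesulfonate F4. Addition of Grignard reagent 2 (1.1 equiv, THF, −78 °C) should give the carbinol 2-{[4-(benzyloxy)phenyl](hydroxy)methyl}-3,5-dimethoxyphenyl trifluoromethanesulfonate F5, which cannot form a quinone methide. Ionic hydrogenation (Et3SiH, CF3CO2H, CH2Cl2, 0 °C) should then give triflate 5, where the fallback comes back to the route.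

**Further compounds**
F1 | step 4 | 2-[4-(benzyloxy)benzyl]-1-ethenyl-3,5-dimethoxybenzene | COc1cc(C=C)c(Cc2ccc(OCc3ccccc3)cc2)c(OC)c1
F2 | step 4 | 1-{(E)-2-[3-(benzyloxy)phenyl]ethenyl}-2-[4-(benzyloxy)benzyl]-3,5-dimethoxybenzene | COc1cc(/C=C/c2cccc(OCc3ccccc3)c2)c(Cc2ccc(OCc3ccccc3)cc2)c(OC)c1
F3 | step 5 | 2-{2-[4-(benzyloxy)benzyl]-3,5-dimethoxyphenyl}-1-[3-(benzyloxy)phenyl]ethan-1-ol (same enantiomer mixture as 10, configuration immaterial) | COc1cc(CC(O)c2cccc(OCc3ccccc3)c2)c(Cc2ccc(OCc3ccccc3)cc2)c(OC)c1
F4 | step 1 | 2-formyl-3,5-dimethoxyphenyl trifluoromethanesulfonate | COc1cc(OC)c(C=O)c(OS(=O)(=O)C(F)(F)F)c1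
F5 | step 1 | racemic 2-{[4-(benzyloxy)phenyl](hydroxy)methyl}-3,5-dimethoxyphenyl trifluoromethanesulfonate | COc1cc(OC)c(C(O)c2ccc(OCc3ccccc3)cc2)c(OS(=O)(=O)C(F)(F)F)c1
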